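All runs were generated by integration with made-up constants; noise was put on by code.

Start from the epsilon run: left-handed product plus left-handed substrate stands above half of the charge, so right-handed material has crossed over. Call that surplus T. Averaged over the last 3 readings, T is 2.5 percentage points in epsilon and 1.3 points in zeta. Multiply T by the charged reagent B: epsilon gives 3.80 mM, the transfer capacity W, and zeta gives 3.80 mM.

all flasks: left-handed substrate 20 mM; right-handed substrate 20 mM; precatalyst 40 µM
- delta: reagent 90 mM; run made earlier
- epsilon: reagent 150 mM; run made earlier
- zeta: reagent 300 mM; run made earlier
- green: reagent 80.0 mM; time 10 h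
- amber: reagent 250 mM; time 10 h

- delta (time / h: left-handed product / %, right-handed product / %, left-handed substrate / %): 0.417: 6.7, 3.9, 43.3; 0.833: 11.8, 7.4, 38.3; 1.33: 18.6, 10.7, 33.3; 2.50: 27.3, 17.7, 25.2; 5.00: 38.6, 26.3, 14.5
- epsilon (time / h: left-handed product / %, right-handed product / %, left-handed substrate / %): 1.00: 21.1, 13.5, 29.5; 2.00: 33.6, 22.8, 18.0; 3.00: 40.5, 29.2, 12.5; 4.00: 45.0, 33.7, 7.7; 5.00: 47.5, 35.8, 4.4
- zeta (time / h: left-handed product / %, right-handed product / %, left-handed substrate / %): 1.00: 34.4, 24.0, 16.5; 2.00: 44.8, 34.7, 6.2; 3.00: 48.9, 41.2, 2.3; 4.00: 50.3, 44.5, 1.2; 5.00: 51.1, 46.0, 0

(readings scatter by 0.5 percentage points)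

* which one finishes higher in excess of left-handed product over right-handed product in the product ("neither" within 2 percentage points) (green / amber / neither)
* excess of left-handed product over right-handed product in the product at the end, green
* excess of left-handed product over right-handed product in the product at the end, amber

- reagent is single-handed; left-handed substrate and right-handed substrate are mirror images of each other, charged as a racemate, each of them at the stated concentration
- the numbers in the tables scatter by 0.5 percentage points (one standard deviation)
- an excess is the difference of the two amounts in percent of their sum
- an excess is below zero if the other one leads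
- the handed part of reagent does not stay in what it makes, so the products of the two hands are mirror images too

Write R and S for the two substrates, P and Q for the two products, and c for conversion, all in percent of both substrates charged. Subtract the two hand balances:

excess = (T + T + S − R) / c

Now draw green's curve. Take the selectivity factor s from the first 3 delta readings as 1.69, so the excess starts near 25.5%. Zeta's first hour gives an apparent left-handed rate constant, reckoned on the charged reagent, k = 0.0616 M⁻¹ min⁻¹.

Next find green's conversion at 10 h, assuming one reagent per product. Holding reagent at its charge gives:

exposure 48.0 M·min, c = 88.7%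

Put that back in, with reagent falling in a straight line:

exposure 37.4 M·min, c = 82.2%

Read the substrate gap S − R at similar conversion from epsilon's fourth reading, 5.9 points. With T = W/B, green's excess at that time is:

(9.5 points + 5.9 points) / 82.2% = 18.7%

Amber's exposure is about 138 M·min, leaving a gap near 0.32 points, so its excess is about 3.36%.

The forecast, lower than my reckoning on both flasks, names green as higher, with 16% (12.5% to 19.5%) for green and 3.2% (1.8% to 5%) for amber, whose excess it calls “just twice the transferred amount”.

    reagent + left-handed substrate → left-handed product (k = 0.150 M⁻¹ min⁻¹)
    reagent + right-handed substrate → right-handed product (k = 0.0890 M⁻¹ min⁻¹)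
    left-handed substrate + racemization catalyst ⇌ right-handed substrate + racemization catalyst, rate k3*[racemization catalyst]*[left-handed substrate] forward; the back reaction follows from the equilibrium constant (k = 280 M⁻¹ min⁻¹)
    reagent ⇌ dormant form (K = 1.40, k = 0.310 min⁻¹)
    precatalyst → racemization catalyst (k = 0.0110 min⁻¹)
    reagent + racemization catalyst → spent catalyst (k = 0.390 M⁻¹ min⁻¹)

Green ends at 17.1% and amber at 4.28%, so green finishes higher. At 10.0 h green still holds 11.5% right-handed and 7.08% left-handed substrate. By 100 h both stand at 0%, so the excess there is T + T, and W gives 9.50% against green's 9.70%. For amber at the same time, W gives 3.04% against 3.93%.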